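**Strategy.** The two carbocyclic halves are bought as rings: the (S)- and (R)-Wieland–Miescher ketones. Ring A of the (S)-derived decalin is a latent oxepanone; hydration of C5=C6, retro-aldol scission of C4–C5 and enolate hydroxylation leave a cyclohexanone (C5) whose neighbouring quaternary carbon carries a CH2CH2C(=O)CMe2OSiMe3 arm. After Negishi union with the (R)-derived enol triflate, the key step closes the oxepanone last: reductive etherification joins the tertiary O–CMe2 oxygen to the ketone carbon, forging the hindered C–O–C link between the CMe2 carbon (alpha to the oxepanone C=O) and the ring-fusion CH, and setting that CH–O stereocentre (trans fusion) in the same operation. SeO2 then installs the diosphenol.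

Key step: step 19

Remarks on the chemistry:
- Both enantiomers of the Wieland–Miescher ketone are assumed to be commercial in enantiopure form.
- Decalin carbons carry terpenoid locants: C10 bears the angular methyl, C3 is the ring-A carbonyl carbon, C5 is the other ring-fusion carbon, C9 is the ring-B carbon next to C10. C11/C12 are the linker carbons. Primed locants belong to the (R)-derived half. "β" is the face of the angular methyl of the same half.
- C8 in 4/20, C5 in 12/13 and C3 in 24/25 are carried as epimer mixtures, since each becomes sp2 in a later step.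

Step 1
Reactants: 1 (S)-Wieland–Miescher ketone
Product: 2 left dienol ether (3-ethoxy-10-methyl-3,5-dien-9-one)
Conditions: HC(OEt)3, p-TsOH (cat.), EtOH, rt
Reagents that add atoms: triethyl orthoformate CCOC(OCC)OCC
Why: Acid-catalysed dienol ether formation should select the conjugated ketone, because the neopentyl C9 ketone resists acyclic ketalisation (as with 17-keto steroids), and it masks the enone for the enolate chemistry that follows.

Step 2
Reactants: 2 left dienol ether
Product: 4 left 8-methyl ketone, via lithium enolate 3 (not isolated)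
Conditions: LiN(i-Pr)2, THF, −78 °C; then MeI, −78 → 0 °C
Reagents that add atoms: iodomethane CI
Why: Kinetic enolate alkylation can only occur at C8 because C10 is quaternary, and the new centre becomes sp2 in step 3.

Step 3
Reactants: 4 left 8-methyl ketone
Product: 6 left enone triflate, via dienol ether triflate 5 (not isolated)
Conditions: KN(SiMe3)2, PhNTf2, THF, −78 → 0 °C; then 1 M HCl, THF, rt
Reagents that add atoms: N-phenylbis(trifluoromethanesulfonimide) O=S(=O)(N(c1ccccc1)S(=O)(=O)C(F)(F)F)C(F)(F)F; water O
Why: Enolisation towards the only α-hydrogen (C8) and O-sulfonylation should give the tetrasubstituted enol triflate (as with 2,2,6-trimethylcyclohexanone), and dilute acid then hydrolyses the dienol ether to the conjugated enone.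

Step 4
Reactants: 6 left enone triflate
Product: 7 left gem-dimethyl triflate (4,4,8,10-tetramethyl-3-oxo-5,8-dien-9-yl triflate)
Conditions: t-BuOK, MeI, THF/t-BuOH, −20 → 0 °C
Reagents that add atoms: iodomethane CI
Why: Deconjugative α,α-dialkylation of the extended dienolate installs the gem-dimethyl group and moves the alkene to C5=C6; the fully substituted enol triflate has no β-hydrogen for elimination and should survive brief cold exposure to the hindered alkoxide.

Step 5
Reactants: 7 left gem-dimethyl triflate
Product: 8 left vinyl diene (9-vinyl-4,4,8,10-tetramethyl-5,8-dien-3-one)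
Conditions: tributyl(vinyl)stannane, Pd(PPh3)4, LiCl, THF, 65 °C
Reagents that add atoms: tributyl(vinyl)stannane C=C[Sn](CCCC)(CCCC)CCCC
Why: Stille coupling of hindered cyclohexenyl triflates is LiCl-accelerated and leaves the ketone and the alkene positions untouched.

Step 6
Reactants: 8 left vinyl diene
Product: 10 left homoallylic alcohol, via alkylborane 9 (not isolated)
Conditions: 9-BBN, THF, 0 °C → rt; then H2O2, NaOH, 0 °C
Reagents that add atoms: hydrogen peroxide OO
Why: 9-BBN should hydroborate only the terminal carbon of the monosubstituted alkene (anti-Markovnikov hydroboration–oxidation), sparing the tetrasubstituted and hindered trisubstituted alkenes and the neopentyl ketone.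

Step 7
Reactants: 10 left homoallylic alcohol
Product: 11 left saturated alcohol (8β-methyl, 9β-CH2CH2OH, 8α-H, 9α-H)
Conditions: [Ir(cod)(PCy3)(py)]PF6 (10 mol %), H2 (20 bar), CH2Cl2, rt
Reagents that add atoms: none
Why: Hydroxyl-directed hydrogenation with Crabtree's catalyst should add H2 cis across the tetrasubstituted C8=C9 bond from the face opposite the axial angular methyl, setting C8 and C9 with methyl and side chain cis to that methyl, while the undirected C5=C6 alkene flanked by two quaternary carbons stays.

Step 8
Reactants: 11 left saturated alcohol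
Product: 12 left β-ketol (5-hydroxy-3-ketone, C5 epimers)
Conditions: Mn(dpm)3 (10 mol %, dpm = dipivaloylmethanate), PhSiH3, O2 (1 atm), i-PrOH/CH2Cl2, 0 °C → rt
Reagents that add atoms: dioxygen O=O
Why: Mukaiyama hydration (hydrogen-atom transfer to C6, O2 capture of the tertiary C5 radical) gives the Markovnikov tertiary alcohol, and either C5 epimer serves because C5 becomes a ketone in step 10.

Step 9
Reactants: 12 left β-ketol
Product: 13 left iodo β-ketol
Conditions: I2, PPh3, imidazole, CH2Cl2, 0 °C
Reagents that add atoms: iodine II
Why: Appel iodination is selective for the primary alcohol, the tertiary aldol hydroxyl being too hindered to react.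

Step 10
Reactants: 13 left iodo β-ketol
Product: 15 left hydroxy diketone, via potassium enolate 14 (not isolated)
Conditions: KN(SiMe3)2 (1.05 equiv), THF, −78 °C; then 2-(phenylsulfonyl)-3-phenyloxaziridine, −78 → −40 °C; AcOH quench
Reagents that add atoms: 2-(phenylsulfonyl)-3-phenyloxaziridine O=S(=O)(N1OC1c1ccccc1)c1ccccc1
Why: Deprotonating the tertiary aldol triggers an anionic retro-aldol cleavage of C4–C5 that releases the ring ketone and, regiospecifically, the tetrasubstituted enolate of the isopropyl ketone, which the Davis oxaziridine should hydroxylate (Davis enolate oxidation) before it equilibrates.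

Step 11
Reactants: 15 left hydroxy diketone
Product: 16 left silyl ether
Conditions: N-(trimethylsilyl)imidazole, CH2Cl2, rt
Reagents that add atoms: N-(trimethylsilyl)imidazole C[Si](C)(C)n1ccnc1
Why: The silylimidazole silylates the hindered tertiary acyloin hydroxyl under neutral conditions without enolising the ketones; the silyl ether protects it during zinc insertion and is the nucleophile of step 19.

Step 12
Reactants: 17 (R)-Wieland–Miescher ketone
Product: 18 right dienol ether
Conditions: HC(OEt)3, p-TsOH (cat.), EtOH, rt
Reagents that add atoms: triethyl orthoformate CCOC(OCC)OCC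
Why: Same selective dienol ether formation as in step 1, in the enantiomeric series.

Step 13
Reactants: 18 right dienol ether
Product: 20 right 8-methyl ketone, via lithium enolate 19 (not isolated)
Conditions: LiN(i-Pr)2, THF, −78 °C; then MeI, −78 → 0 °C
Reagents that add atoms: iodomethane CI
Why: Enolate alkylation at the only enolisable position, C8; this carbon ends as the methyl-bearing alkene carbon of the target.

Step 14
Reactants: 20 right 8-methyl ketone
Product: 22 right enone triflate, via dienol ether triflate 21 (not isolated)
Conditions: KN(SiMe3)2, PhNTf2, THF, −78 → 0 °C; then 1 M HCl, THF, rt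
Reagents that add atoms: N-phenylbis(trifluoromethanesulfonimide) O=S(=O)(N(c1ccccc1)S(=O)(=O)C(F)(F)F)C(F)(F)F; water O
Why: Enol triflate formation fixes the tetrasubstituted C8'=C9' alkene of the target and provides the coupling handle at C9'; acid unmasks the enone.

Step 15
Reactants: 22 right enone triflate
Product: 23 right gem-dimethyl triflate
Conditions: t-BuOK, MeI, THF/t-BuOH, −20 → 0 °C
Reagents that add atoms: iodomethane CI
Why: Deconjugative gem-dimethylation as in step 4 builds C4' and places the alkene at C5'=C6', where the right half needs its oxygen.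

Step 16
Reactants: 23 right gem-dimethyl triflate
Product: 25 right diol triflate (3-OH, 6-OH, 5-H and 6-OH anti to the angular methyl), via borane adduct 24 (not isolated)
Conditions: BH3·THF (excess), THF, 0 °C → rt; then H2O2, NaOH, 0 °C
Reagents that add atoms: hydrogen peroxide OO
Why: Borane reduces the C3' ketone and hydroborates C5'=C6' cis from the face opposite the angular methyl with boron on the less hindered C6', while the electron-poor tetrasubstituted enol triflate alkene should not react.

Step 17
Reactants: 25 right diol triflate
Product: 26 right diketone triflate (3,6-dioxo, 5-H trans to the angular methyl)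
Conditions: Dess–Martin periodinane, NaHCO3, CH2Cl2, rt
Reagents that add atoms: none
Why: Dess–Martin oxidation of both secondary alcohols gives the 3,6-diketone without touching the enol triflate.

Step 18
Reactants: 16 left silyl ether; 26 right diketone triflate
Product: 28 coupled seco ketone silyl ether, via alkylzinc iodide 27 (not isolated)
Conditions: Zn dust (activated), LiCl, THF, 40 °C; then 26, Pd(OAc)2 (5 mol %), SPhos (10 mol %), THF/NMP, 50 °C
Reagents that add atoms: none
Why: Knochel zinc insertion into the primary iodide tolerates the ketones and the silyl ether, and Negishi sp3–sp2 coupling with the hindered enol triflate should join the halves at C12–C9' without touching a stereocentre.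

Step 19
Reactants: 28 coupled seco ketone silyl ether
Product: 30 oxepanone (ring B' still the 6'-ketone), via oxocarbenium triflate 29 (not isolated)
Conditions: Et3SiH (5 equiv), TMSOTf (0.2 equiv), CH2Cl2, −78 → −20 °C
Reagents that add atoms: none
Why: TMSOTf silylates the ring ketone (C5), the tertiary trimethylsilyl ether oxygen of the side chain adds to it, and loss of disiloxane gives the seven-membered cyclic oxocarbenium ion 29, which Et3SiH reduces irreversibly. The closest known reaction type is the Noyori/Nicolaou reductive etherification (reductive hydroxy-ketone cyclisation to oxepanes). The oxepanone closes by O–C5 bond formation in a 7-exo-trig attack of oxygen on the carbonyl carbon (ring atoms O, CMe2, C=O, CH2, CH2, quaternary C10, C5). The new CH–O stereocentre should be set by hydride delivery to the face of 29 opposite the three β-substituents of the cyclohexane (angular methyl, C9 side chain, C8 methyl), which places oxygen cis to the angular methyl and gives the trans ring fusion. The step needs chemoselectivity among five ketones: only C5 has a silyl ether within reach, so an oxocarbenium ion should form there alone, while the hindered C3, C3' and C6' ketones can only be reduced by the slow bimolecular pathway at low temperature. Capture of C5 by the neighbouring chain carbonyl oxygen (six-membered ion) is the main competitor and should lose because that oxygen is a much weaker donor than the silyl ether.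

Step 20
Reactants: 30 oxepanone
Product: 31 CNP0302807.1
Conditions: SeO2, dioxane, 60 °C
Reagents that add atoms: selenium dioxide O=[Se]=O
Why: Riley oxidation: SeO2 should attack the conjugated dienol of the C6' ketone at C7', the only methylene that is both α to a ketone and allylic, and the resulting 6',7'-dione tautomerises to the C5'=C6' diosphenol of the target.

**Compound list**

1 | (S)-Wieland–Miescher ketone, (8aS)-8a-methyl-3,4,8,8a-tetrahydronaphthalene-1,6(2H,7H)-dione | C[C@]12CCC(=O)C=C1CCCC2=O | starting material
2 | left dienol ether: 3-ethoxy-10-methyl-decalin-3,5-dien-9-one, C10 as in 1 | C[C@]12CCC(OCC)=CC1=CCCC2=O | intermediate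
3 | lithium C8=C9 enolate of 2 | C[C@]12CCC(OCC)=CC1=CCC=C2[O-].[Li+] | intermediate
4 | left 8-methyl ketone: 3-ethoxy-8,10-dimethyl-decalin-3,5-dien-9-one (C8 epimers) | C[C@]12CCC(OCC)=CC1=CCC(C)C2=O | intermediate
5 | left dienol ether triflate: 3-ethoxy-8,10-dimethyl-decalin-3,5,8-trien-9-yl triflate | C[C@]12CCC(OCC)=CC1=CCC(C)=C2OS(=O)(=O)C(F)(F)F | intermediate
6 | left enone triflate: 8,10-dimethyl-3-oxo-decalin-4,8-dien-9-yl triflate | C[C@]12CCC(=O)C=C1CCC(C)=C2OS(=O)(=O)C(F)(F)F | intermediate
7 | left gem-dimethyl triflate: 4,4,8,10-tetramethyl-3-oxo-decalin-5,8-dien-9-yl triflate | C[C@]12CCC(=O)C(C)(C)C1=CCC(C)=C2OS(=O)(=O)C(F)(F)F | intermediate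
8 | left vinyl diene: 4,4,8,10-tetramethyl-9-vinyl-decalin-5,8-dien-3-one | C[C@]12CCC(=O)C(C)(C)C1=CCC(C)=C2C=C | intermediate
9 | B-alkyl-9-borabicyclononane adduct of 8 (boron on C12) | C[C@]12CCC(=O)C(C)(C)C1=CCC(C)=C2CCB1C2CCCC1CCC2 | intermediate
10 | left homoallylic alcohol: 9-(2-hydroxyethyl)-4,4,8,10-tetramethyl-decalin-5,8-dien-3-one | C[C@]12CCC(=O)C(C)(C)C1=CCC(C)=C2CCO | intermediate
11 | left saturated alcohol: 9β-(2-hydroxyethyl)-4,4,8β,10β-tetramethyl-decal-5-en-3-one (8-H and 9-H trans to the angular methyl) | OCC[C@H]1[C@@H](C)CC=C2C(C)(C)C(=O)CC[C@@]21C | intermediate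
12 | left β-ketol: 5-hydroxy-9β-(2-hydroxyethyl)-4,4,8β,10β-tetramethyl-decalin-3-one (C5 epimers) | OCC[C@H]1[C@@H](C)CCC2(O)C(C)(C)C(=O)CC[C@@]21C | intermediate
13 | left iodo β-ketol: 5-hydroxy-9β-(2-iodoethyl)-4,4,8β,10β-tetramethyl-decalin-3-one | ICC[C@H]1[C@@H](C)CCC2(O)C(C)(C)C(=O)CC[C@@]21C | intermediate
14 | potassium enolate of the seco isopropyl ketone (ring ketone free) | ICC[C@H]1[C@@H](C)CCC(=O)[C@]1(C)CCC([O-])=C(C)C.[K+] | intermediate
15 | left hydroxy diketone: 2-(4-hydroxy-4-methyl-3-oxopentyl)-3-(2-iodoethyl)-2,4-dimethylcyclohexanone, with 2-methyl, 3-iodoethyl and 4-methyl all cis | ICC[C@H]1[C@@H](C)CCC(=O)[C@]1(C)CCC(=O)C(C)(C)O | intermediate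
16 | left silyl ether: trimethylsilyl ether of 15 | ICC[C@H]1[C@@H](C)CCC(=O)[C@]1(C)CCC(=O)C(C)(C)O[Si](C)(C)C | intermediate
17 | (R)-Wieland–Miescher ketone, (8aR)-8a-methyl-3,4,8,8a-tetrahydronaphthalene-1,6(2H,7H)-dione | C[C@@]12CCC(=O)C=C1CCCC2=O | starting material
18 | right dienol ether (enantiomer of 2) | C[C@@]12CCC(OCC)=CC1=CCCC2=O | intermediate
19 | lithium C8=C9 enolate of 18 | C[C@@]12CCC(OCC)=CC1=CCC=C2[O-].[Li+] | intermediate
20 | right 8-methyl ketone (C8 epimers) | C[C@@]12CCC(OCC)=CC1=CCC(C)C2=O | intermediate
21 | right dienol ether triflate | C[C@@]12CCC(OCC)=CC1=CCC(C)=C2OS(=O)(=O)C(F)(F)F | intermediate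
22 | right enone triflate (enantiomer of 6) | C[C@@]12CCC(=O)C=C1CCC(C)=C2OS(=O)(=O)C(F)(F)F | intermediate
23 | right gem-dimethyl triflate (enantiomer of 7) | C[C@@]12CCC(=O)C(C)(C)C1=CCC(C)=C2OS(=O)(=O)C(F)(F)F | intermediate
24 | borane adduct of 23, drawn as the 3-O-BH2 / 6-BH2 form | C[C@@]12CCC(OB)C(C)(C)[C@H]1[C@H](B)CC(C)=C2OS(=O)(=O)C(F)(F)F | intermediate
25 | right diol triflate: 3,6-dihydroxy-4,4,8,10-tetramethyl-decal-8-en-9-yl triflate (5-H and 6-OH trans to the angular methyl, C3 epimers) | C[C@@]12CCC(O)C(C)(C)[C@H]1[C@H](O)CC(C)=C2OS(=O)(=O)C(F)(F)F | intermediate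
26 | right diketone triflate: 4,4,8,10-tetramethyl-3,6-dioxo-decal-8-en-9-yl triflate (5-H trans to the angular methyl) | C[C@@]12CCC(=O)C(C)(C)[C@H]1C(=O)CC(C)=C2OS(=O)(=O)C(F)(F)F | intermediate
27 | alkylzinc iodide from 16 | I[Zn]CC[C@H]1[C@@H](C)CCC(=O)[C@]1(C)CCC(=O)C(C)(C)O[Si](C)(C)C | intermediate
28 | coupled seco ketone silyl ether: 16 with iodine replaced by C9' of the 3',6'-dioxo-8'-ene decalin | C[C@@]12CCC(=O)C(C)(C)[C@H]1C(=O)CC(C)=C2CC[C@H]1[C@@H](C)CCC(=O)[C@]1(C)CCC(=O)C(C)(C)O[Si](C)(C)C | intermediate
29 | seven-membered cyclic oxocarbenium triflate (C5=O+–CMe2) | C[C@@]12CCC(=O)C(C)(C)[C@H]1C(=O)CC(C)=C2CC[C@H]1[C@@H](C)CCC2=[O+]C(C)(C)C(=O)CC[C@@]21C.[O-]S(=O)(=O)C(F)(F)F | intermediate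
30 | oxepanone: target skeleton with trans-fused 2,2-dimethyloxepan-3-one (O on C5 cis to the angular methyl) and ring B' as the 6'-ketone (5'-H, 7'-H2, 8'-ene) | C[C@@]12CCC(=O)C(C)(C)[C@H]1C(=O)CC(C)=C2CC[C@H]1[C@@H](C)CC[C@H]2OC(C)(C)C(=O)CC[C@@]21C | intermediate
31 | CNP0302807.1 | CC1=C(CC[C@H]2[C@@H](C)CC[C@H]3OC(C)(C)C(=O)CC[C@@]32C)[C@]2(C)CCC(=O)C(C)(C)C2=C(O)C1=O | target

**Step count.** Total 20 steps; longest linear sequence 14 steps (steps 1–11, 18, 19, 20).

**Steps most likely to fail, with fallbacks**

Step 19. The activated ring ketone may be captured by the neighbouring chain carbonyl oxygen instead of the silyl ether (six-membered oxocarbenium ion, tetrahydropyran products), other ketones may be reduced, or hydride may arrive on the wrong face. The fallback sets out from 28 and separates ring closure from reduction. Zn(OTf)2 and EtSH in CH2Cl2 at 0 °C should convert the silyl ether and ring ketone, under reversible ketalisation, into the seven-membered mixed O,S-ketal F1. Ph3SnH with AIBN in toluene at 110 °C then cleaves the C–S bond; the α-alkoxy radical takes hydrogen from the open α face, and the route is rejoined at 30.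

Step 20. Late oxidation may be unselective (allylic oxidation at C12' or the C8' methyl, attack on other ketone methylenes), or the β,γ-unsaturated ketone may first isomerise into conjugation. The fallback moves the oxidation to the fragment stage and starts from 26. SeO2 in dry dioxane at 60 °C should give the diosphenol triflate F2, which Ac2O, Et3N and DMAP convert into the enol acetate F3. Negishi coupling of F3 with the zinc reagent 27 (made from 16 as in step 18) gives the coupled acetate F4. Et3SiH and TMSOTf, as in step 19, close the oxepanone to the acetate F5. K2CO3 (cat.) in MeOH removes the acetate and the route comes back at 31.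

Step 10. After the retro-aldol cleavage, proton transfer between the new ring ketone and the enolate, or aldol re-closure, may outrun the oxygen transfer, giving hydroxylation at the wrong carbon or returned starting material. The fallback sets out from 13. KN(SiMe3)2 is added at −78 °C with Me3SiCl already present, so the enolate is trapped at once as the tetrasubstituted silyl enol ether F6. OsO4 (cat.) with N-methylmorpholine N-oxide in acetone/water then dihydroxylates the enol ether (the primary iodide is inert to it) and collapses to the α-hydroxy ketone, rejoining the route at 15.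

Further compounds
F1 | step 19 | seven-membered mixed O,S-ketal (5-ethylsulfanyl oxepanone, C5 epimers) | C[C@@]12CCC(=O)C(C)(C)[C@H]1C(=O)CC(C)=C2CC[C@H]1[C@@H](C)CCC2(SCC)OC(C)(C)C(=O)CC[C@@]21C
F2 | step 20 | diosphenol triflate: 6-hydroxy-4,4,8,10-tetramethyl-3,7-dioxo-decalin-5,8-dien-9-yl triflate | C[C@@]12CCC(=O)C(C)(C)C1=C(O)C(=O)C(C)=C2OS(=O)(=O)C(F)(F)F
F3 | step 20 | enol acetate of F2 | C[C@@]12CCC(=O)C(C)(C)C1=C(OC(C)=O)C(=O)C(C)=C2OS(=O)(=O)C(F)(F)F
F4 | step 20 | coupled acetate: seco ketone silyl ether with the acetylated diosphenol ring B' | C[C@@]12CCC(=O)C(C)(C)C1=C(OC(C)=O)C(=O)C(C)=C2CC[C@H]1[C@@H](C)CCC(=O)[C@]1(C)CCC(=O)C(C)(C)O[Si](C)(C)C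
F5 | step 20 | oxepanone acetate (O-acetyl derivative of 31) | C[C@@]12CCC(=O)C(C)(C)C1=C(OC(C)=O)C(=O)C(C)=C2CC[C@H]1[C@@H](C)CC[C@H]2OC(C)(C)C(=O)CC[C@@]21C
F6 | step 10 | tetrasubstituted trimethylsilyl enol ether of the seco isopropyl ketone | ICC[C@H]1[C@@H](C)CCC(=O)[C@]1(C)CCC(O[Si](C)(C)C)=C(C)C
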